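Compound numbers are fixed by the steps below and used in every section. The target is 17, the key-step precursors are diene 6 and ynone 11, and the key-step product is deoxybenzoin 14.

## The problem

Target 17, 6-hydroxy-7-methoxy-3-(3,4,5-trimethoxyphenyl)-4H-chromen-4-one, is an isoflavone: benzene ring A fused to 4-pyranone ring C, with aryl ring B on C3. It has no stereocentre, so the task is only to place substituents and close two rings in a workable order. Ring B is symmetric and available as an arylacetic acid, and ring C is classically closed last from a 2-hydroxyphenyl benzyl ketone and a one-carbon electrophile. Ring A is the real difficulty: a 1,2,4,5-tetrasubstituted benzene with oxygens on C6, C7 and C8a, the acyl carbon on C4a and hydrogens on C5 and C8, in which the neighbouring oxygens on C6 (free hydroxyl) and C7 (methyl ether) must be told apart. Reagent choice is limited by the four aryl methyl ethers (no BBr3, no hot AlCl3), by the electron-rich C6 phenol (best kept masked to the end), and by the chromone enone C2=C3–C4=O, which hydroxide opens and hydrogen can over-reduce. The enabling feature is the run C8a–C8–C7–C6 of ring A, which carries oxygen on its first, third and fourth carbons and so maps onto a 1,1,3,4-tetraoxygenated butadiene, while the pair C5–C4a (a CH beside an acyl-bearing carbon) maps onto a terminal acetylenic ketone. The second oxygen on the ketene acetal carbon is the leaving group that lets the cycloadduct aromatise, so ring A can be built from open-chain pieces with its three oxygens already differentiated.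

## Retrosynthesis

**17 from 16.** The O–CH2Ph bond at C6 is cut last. A benzyl ether is chosen for this oxygen because it must pass through a lithium amide, a thermal cycloaddition with acid work-up and a hot formamide acetal. Its removal by hydrogenolysis leaves the methyl ethers untouched. Precursor 16 differs from 17 only in this group, which is what keeps C6 and C7 distinct throughout.

**16 from 14.** O1–C2 and C2–C3 are cut, which removes C2 and opens ring C to the 2-hydroxyphenyl benzyl ketone 14. The neighbouring cut, forming C4–C4a on a preformed aryl ether, would bring back arene acylation and its regiochemical question. Forward, the formamide acetal must condense only at the doubly activated methylene, and enaminone 15 must close on the ortho phenol.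

**14 from 6 and 11 (key disconnection).** C5–C6 and C4a–C8a of ring A are cut. This gives {[(1Z,3Z)-4-(benzyloxy)-1,3-dimethoxybuta-1,3-dien-1-yl]oxy}(trimethyl)silane 6 and 1-(3,4,5-trimethoxyphenyl)but-3-yn-2-one 11.
- Against Friedel–Crafts acylation of an oxygenated phenol, this cut needs no Lewis acid next to the benzyl ether and leaves no choice of position on the ring.
- The methoxy, benzyloxy and hydroxyl groups each arrive on a defined carbon of the diene, and the ketone arrives with its benzylic methylene in place.
- Both precursors are acyclic and three steps or fewer from bought materials.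
- Forward, the diene C4 must bond to the terminal alkyne carbon. Cycloadduct 12 must then aromatise by loss of methanol, not of the silyloxy group, via silyl ether 13.

**6 from 5, 3, 1 and 2.** The O–Si bond is cut to the 3-methoxy enoate 5. The enol ether O–CH3 is cut (through ketal 4) to β-keto ester 3, and the C4–OBn bond is cut to methyl 4-chloroacetoacetate 1 and benzyl alcohol 2. Each forward step is a standard operation on a β-keto ester, and the ether on C4 is set before the enol ether so that no allylic substitution problem arises.

**11 from 9 and 7.** The alkyne–carbonyl bond is cut to the N-methoxy-N-methylamide 9, made from 3,4,5-trimethoxyphenylacetic acid 7 through acyl imidazole 8. Forward, the acetylide must add once (chelate 10). The terminal ynone must also be kept from the amine released on work-up.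

## Roads not taken

**Alternative 1: isoxazole as masked ring C.**
- Cut and key step: the C3–C4 bond is cut. 2,5-Bis(benzyloxy)-4-methoxybenzonitrile oxide A2 would add to the pyrrolidine enamine A3 of the ring B arylacetaldehyde, and loss of pyrrolidine would give 3-[2,5-bis(benzyloxy)-4-methoxyphenyl]-4-(3,4,5-trimethoxyphenyl)isoxazole A1. Hydrogenation would cleave the N–O bond and both benzyl ethers, and acid hydrolysis of the vinylogous amide would close ring C.
- Merits: the cycloaddition is regiochemically dependable, with the nitrile oxide carbon bonding to the enamine β-carbon. The isoxazole is a robust, storable carrier of the 1,3-dicarbonyl, and unmasking and deprotection can share one operation.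
- Weak points: ring A must first exist as a fully substituted benzaldehyde, so the C6/C7 differentiation is pushed back into several steps of arene substitution chemistry. The ortho-alkoxy, electron-rich nitrile oxide A2 is prone to dimerise. The arylacetaldehyde behind A3 is delicate, and hydrolysis of the amino enone needs acid and heat.
- Comparison: this road is better in the stability of its intermediates and in the reliability of each single step. The chosen plan is shorter and takes the ring A oxygen pattern from acyclic esters with no arene substitution.

**Alternative 2: aryne annulation with an α-formyl arylacetate.**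
- Cut and key step: O1–C8a and C4–C4a are cut. CsF would release 4,5-bis(benzyloxy)benzyne from silyl triflate A5. The enolate oxygen of methyl 3-oxo-2-(3,4,5-trimethoxyphenyl)propanoate A6 would add, and the aryl anion would attack the ester to give 6,7-bis(benzyloxy)-3-(3,4,5-trimethoxyphenyl)chromen-4-one A4.
- Merits: it is the most convergent of the four, with ring C and both ring fusions bonds made in one operation under nearly neutral conditions.
- Weak points: the aryne must be symmetric to avoid a regiochemical mixture, so C6 and C7 arrive with identical benzyl ethers. After debenzylation the two hydroxyls would have to be separated by selective 7-O-methylation, which rests on a modest acidity difference. β-Dicarbonyl enolates also tend to attack arynes through carbon (acyl-alkylation), so the required O-arylation is not assured. The aryne precursor A5 itself needs several steps.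
- Comparison: this road would be shorter after the union if both selectivities held. The chosen plan offers an unambiguous assignment of C6 and C7 and a cycloaddition whose regiochemistry is fixed by the substrate.

**Alternative 3: carbene insertion into an O-methyl C–H bond.**
- Cut and key step: C2–C3 is cut. Dirhodium tetraacetate Rh2(OAc)4 (divalent rhodium) would convert diazo ketone A8, 1-[5-(benzyloxy)-2,4-dimethoxyphenyl]-2-diazo-2-(3,4,5-trimethoxyphenyl)ethan-1-one, into a carbene. Insertion into a C–H bond of the ortho methoxy group would give racemic 6-(benzyloxy)-7-methoxy-3-(3,4,5-trimethoxyphenyl)chroman-4-one A7.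
- Merits: C2 comes from a methyl ether already present, no one-carbon reagent is needed, and the stereocentre at C3 is irrelevant because it is removed later.
- Weak points: the carbene can attack the ether oxygen to form a five-membered oxonium ylide, and a 1,2-methyl shift would contract ring C. Six-membered insertion is in any case the less favoured ring size. A7 needs a further dehydrogenation to reach the isoflavone oxidation level. A8 is made by diazo transfer onto the very kind of deoxybenzoin that a formamide acetal converts directly.
- Comparison: this road needs no moisture-sensitive diene, which is a real advantage in handling. It is longer, leaves ring A to arene chemistry, and its key step has a serious competing pathway. The chosen plan has a crude silyl ketene acetal to handle but a key step with one sensible outcome.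

Key step: step 6

Remarks on the chemistry:
- The double-bond geometries written for diene 6 are those expected from kinetic γ-deprotonation of 5. Neither survives aromatisation, so a mixture of geometric isomers would serve as long as the s-cis conformer is reachable.
- Enolates and alkoxides of numbered compounds formed in the flask are counted as the same compound.

## Route

Step 1
Reactants: 1 methyl 4-chloro-3-oxobutanoate (methyl 4-chloroacetoacetate); 2 benzyl alcohol
Product: 3 methyl 4-(benzyloxy)-3-oxobutanoate
Conditions: NaH (2.2 equiv), 2 (1.05 equiv), THF, 0 °C to rt; then cold aq. HCl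
Reagents that add atoms: none
Why: Williamson-type etherification at the α-chloro ketone carbon (SN2); the second equivalent of NaH keeps the β-keto ester as its enolate, which shields the methyl ester from transesterification by sodium benzyloxide.

Step 2
Reactants: 3 methyl 4-(benzyloxy)-3-oxobutanoate
Product: 5 methyl (2E)-4-(benzyloxy)-3-methoxybut-2-enoate, via dimethyl ketal 4 (not isolated)
Conditions: HC(OMe)3 (1.5 equiv), H2SO4 (cat.), MeOH, rt; then strip MeOH, TsOH·H2O (cat.), 110 °C
Reagents that add atoms: trimethyl orthoformate, COC(OC)OC; methanol, CO
Why: Acid-catalysed ketalisation with the orthoformate as water scavenger, then thermal loss of methanol from ketal 4; conjugation with the ester puts the double bond at C2–C3, and the E isomer (methoxy trans to the ester) is the thermodynamic one, as with simple 3-methoxybut-2-enoates.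

Step 3
Reactants: 5 methyl (2E)-4-(benzyloxy)-3-methoxybut-2-enoate
Product: 6 {[(1Z,3Z)-4-(benzyloxy)-1,3-dimethoxybuta-1,3-dien-1-yl]oxy}(trimethyl)silane
Conditions: LiN(iPr)2 (1.1 equiv), THF, −78 °C; Me3SiCl (1.2 equiv), −78 to 0 °C; evaporate, dry pentane, filter under argon; used crude
Reagents that add atoms: chlorotrimethylsilane, C[Si](C)(C)Cl
Why: Kinetic γ-deprotonation of a 3-alkoxy enoate (the C4 methylene lies cis to the ester in the E isomer) gives the extended dienolate, which Me3SiCl traps on oxygen; this is the standard preparation of silyl ketene acetal dienes.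

Step 4
Reactants: 7 2-(3,4,5-trimethoxyphenyl)acetic acid
Product: 9 N-methoxy-N-methyl-2-(3,4,5-trimethoxyphenyl)acetamide, via acyl imidazole 8 (not isolated)
Conditions: 1,1'-carbonyldiimidazole (1.1 equiv), CH2Cl2, rt; then MeNHOMe·HCl (1.2 equiv), rt
Reagents that add atoms: N,O-dimethylhydroxylamine hydrochloride, CNOC.Cl
Why: Amide coupling through acyl imidazole 8; the imidazole set free takes up the hydrochloride, so no stronger base touches the benzylic methylene.

Step 5
Reactants: 9 N-methoxy-N-methyl-2-(3,4,5-trimethoxyphenyl)acetamide
Product: 11 1-(3,4,5-trimethoxyphenyl)but-3-yn-2-one, via bromomagnesium hemiaminal 10 (not isolated)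
Conditions: HC≡CMgBr (0.5 M in THF, 2.5 equiv), THF, −20 to 0 °C; inverse quench into 1 M aq. HCl/Et2O at 0 °C; used promptly
Reagents that add atoms: ethynylmagnesium bromide, C#C[Mg]Br
Why: Weinreb ketone synthesis: the acetylide adds once and chelate 10 holds until the quench; pouring into cold acid protonates the released N,O-dimethylhydroxylamine before it can add to the terminal ynone.

Step 6
Reactants: 6 {[(1Z,3Z)-4-(benzyloxy)-1,3-dimethoxybuta-1,3-dien-1-yl]oxy}(trimethyl)silane; 11 1-(3,4,5-trimethoxyphenyl)but-3-yn-2-one
Product: 14 1-[5-(benzyloxy)-2-hydroxy-4-methoxyphenyl]-2-(3,4,5-trimethoxyphenyl)ethan-1-one, via cyclohexadiene cycloadduct 12 (not isolated), via aryl trimethylsilyl ether 13 (not isolated)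
Conditions: 6 (1.5 equiv), toluene, rt to 60 °C; then 1 M aq. HCl, THF, rt
Reagents that add atoms: none
Why: This is a polarised, asynchronous Diels–Alder cycloaddition of an electron-rich ketene acetal diene with an acetylenic ketone followed by aromatisation, the known benzannulation of 1,1,3-trioxygenated silyl ketene acetal dienes to ortho-hydroxyaryl ketones. The largest HOMO coefficient of 6 is at C4, which is fed by both C1 oxygens and the C3 methoxy group against the single benzyloxy donor working towards C1, and the largest LUMO coefficient of 11 is at the unsubstituted alkyne carbon, so C4 bonds there (C5–C6) and C1 bonds to the acyl-bearing carbon (C4a–C8a). Ring A is closed as a six-membered carbocycle by the [4+2] cycloaddition, suprafacial on both partners; if the union is stepwise (vinylogous Mukaiyama–Michael addition first), the second bond forms by 6-exo-trig attack of the allenyl enolate on the oxocarbenium carbon and the same ring results. Adduct 12 is a cyclohexa-1,4-diene whose ketal carbon cannot remain tetrahedral in an arene: acid expels methanol, the hydrogen on the benzyloxy-bearing carbon is lost, and silyl ether 13 is hydrolysed to phenol 14, which is held by a hydrogen bond to the ketone. The benzyloxy group cannot leave, because its carbon is the only saturated ring carbon that carries a hydrogen and the ketal carbon has none to give. The two stereocentres of 12 disappear on aromatisation and no stereocentre is formed. The step needs regioselectivity, secured by the three-against-one donor pattern of 6 and the terminal alkyne of 11. It also needs the right sense of aromatisation, secured by the mixed methyl silyl ketal: acid either expels methanol or cleaves the O–Si bond, and both paths end at the phenol.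

Step 7
Reactants: 14 1-[5-(benzyloxy)-2-hydroxy-4-methoxyphenyl]-2-(3,4,5-trimethoxyphenyl)ethan-1-one
Product: 16 6-(benzyloxy)-7-methoxy-3-(3,4,5-trimethoxyphenyl)-4H-chromen-4-one, via enaminone 15 (not isolated)
Conditions: Me2NCH(OMe)2 (3 equiv), toluene, 90 °C
Reagents that add atoms: N,N-dimethylformamide dimethyl acetal, COC(OC)N(C)C
Why: Condensation of the formamide acetal at the doubly activated benzylic methylene gives enaminone 15, and the ortho phenol closes ring C by 6-endo conjugate addition and loss of dimethylamine; this is the standard isoflavone synthesis from 2-hydroxydeoxybenzoins.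

Step 8
Reactants: 16 6-(benzyloxy)-7-methoxy-3-(3,4,5-trimethoxyphenyl)-4H-chromen-4-one
Product: 17 6-hydroxy-7-methoxy-3-(3,4,5-trimethoxyphenyl)-4H-chromen-4-one
Conditions: H2 (1 atm), 10% Pd/C, EtOAc–MeOH, rt; stopped at full conversion
Reagents that add atoms: none
Why: Catalytic hydrogenolysis of an aryl benzyl ether; it is much faster than reduction of the chromone C2–C3 double bond, and the aryl methyl ethers are inert.

## Compound list

1 | methyl 4-chloro-3-oxobutanoate (methyl 4-chloroacetoacetate) | COC(=O)CC(=O)CCl | starting material
2 | benzyl alcohol | OCc1ccccc1 | starting material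
3 | methyl 4-(benzyloxy)-3-oxobutanoate | COC(=O)CC(=O)COCc1ccccc1 | intermediate
4 | methyl 4-(benzyloxy)-3,3-dimethoxybutanoate | COC(=O)CC(OC)(OC)COCc1ccccc1 | intermediate (not isolated)
5 | methyl (2E)-4-(benzyloxy)-3-methoxybut-2-enoate | CO/C(COCc1ccccc1)=C/C(=O)OC | intermediate
6 | {[(1Z,3Z)-4-(benzyloxy)-1,3-dimethoxybuta-1,3-dien-1-yl]oxy}(trimethyl)silane | CO/C(O[Si](C)(C)C)=C/C(OC)=C/OCc1ccccc1 | intermediate
7 | 2-(3,4,5-trimethoxyphenyl)acetic acid | COc1cc(CC(=O)O)cc(OC)c1OC | starting material
8 | 1-(1H-imidazol-1-yl)-2-(3,4,5-trimethoxyphenyl)ethan-1-one | COc1cc(CC(=O)n2ccnc2)cc(OC)c1OC | intermediate (not isolated)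
9 | N-methoxy-N-methyl-2-(3,4,5-trimethoxyphenyl)acetamide | COc1cc(CC(=O)N(C)OC)cc(OC)c1OC | intermediate
10 | bromomagnesium 2-[methoxy(methyl)amino]-1-(3,4,5-trimethoxyphenyl)but-3-yn-2-olate (racemic) | C#CC(Cc1cc(OC)c(OC)c(OC)c1)(O[Mg]Br)N(C)OC | intermediate (not isolated)
11 | 1-(3,4,5-trimethoxyphenyl)but-3-yn-2-one | C#CC(=O)Cc1cc(OC)c(OC)c(OC)c1 | intermediate
12 | 1-{3-(benzyloxy)-4,6-dimethoxy-6-[(trimethylsilyl)oxy]cyclohexa-1,4-dien-1-yl}-2-(3,4,5-trimethoxyphenyl)ethan-1-one (mixture of diastereomers, racemic) | COC1(O[Si](C)(C)C)C=C(OC)C(OCc2ccccc2)C=C1C(=O)Cc1cc(OC)c(OC)c(OC)c1 | intermediate (not isolated)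
13 | 1-{5-(benzyloxy)-4-methoxy-2-[(trimethylsilyl)oxy]phenyl}-2-(3,4,5-trimethoxyphenyl)ethan-1-one | COc1cc(O[Si](C)(C)C)c(cc1OCc1ccccc1)C(=O)Cc1cc(OC)c(OC)c(OC)c1 | intermediate (not isolated)
14 | 1-[5-(benzyloxy)-2-hydroxy-4-methoxyphenyl]-2-(3,4,5-trimethoxyphenyl)ethan-1-one | COc1cc(O)c(cc1OCc1ccccc1)C(=O)Cc1cc(OC)c(OC)c(OC)c1 | intermediate
15 | 1-[5-(benzyloxy)-2-hydroxy-4-methoxyphenyl]-3-(dimethylamino)-2-(3,4,5-trimethoxyphenyl)prop-2-en-1-one (double-bond geometry not defined) | COc1cc(O)c(cc1OCc1ccccc1)C(=O)C(=CN(C)C)c1cc(OC)c(OC)c(OC)c1 | intermediate (not isolated)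
16 | 6-(benzyloxy)-7-methoxy-3-(3,4,5-trimethoxyphenyl)-4H-chromen-4-one | COc1cc2occ(-c3cc(OC)c(OC)c(OC)c3)c(=O)c2cc1OCc1ccccc1 | intermediate
17 | 6-hydroxy-7-methoxy-3-(3,4,5-trimethoxyphenyl)-4H-chromen-4-one | COc1cc2occ(-c3cc(OC)c(OC)c(OC)c3)c(=O)c2cc1O | target

## Step count and risks

Total steps: 8. Longest linear sequence: 6 steps (steps 1, 2, 3, 6, 7 and 8); the ynone branch (steps 4 and 5) joins at step 6.

**Step 6 (key step).**
- What may go wrong: the cycloaddition may be slow if the benzyloxy group of the diene sits on the inside of the s-cis conformer. The doubly activated methylene of the ynone may protonate and destroy the silyl ketene acetal. The terminal ynone may polymerise on warming. Aromatisation may take the minor course of losing the silyloxy group, which would leave the C8a oxygen methylated.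
- Fallback: it sets out from acid 7 and returns at 14. Friedel–Crafts acylation of commercial 2-methoxybenzene-1,4-diol F1 with 7 in BF3·OEt2 at about 80 °C should occur at the position para to the methoxy group and ortho to a hydroxyl. This would give 1-(2,5-dihydroxy-4-methoxyphenyl)-2-(3,4,5-trimethoxyphenyl)ethan-1-one F2. Benzylation of the non-chelated 5-hydroxyl (BnBr, K2CO3, acetone) would then give 14.

**Step 3.**
- What may go wrong: competing C-silylation, incomplete γ-deprotonation next to the benzyloxy group, hydrolysis of the silyl ketene acetal during isolation, or formation of the unreactive geometric isomer.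
- Fallback: it sets out from 3 and returns at 14, using the well-established 1,3-bis(silyloxy) diene class. Silylation of 3 (Me3SiCl, Et3N) would give methyl (2Z)-4-(benzyloxy)-3-[(trimethylsilyl)oxy]but-2-enoate F3. LiN(iPr)2/Me3SiCl would then give 4-(benzyloxy)-1-methoxy-1,3-bis[(trimethylsilyl)oxy]buta-1,3-diene F4. Cycloaddition of F4 with 11 and acid work-up would give 1-[5-(benzyloxy)-2,4-dihydroxyphenyl]-2-(3,4,5-trimethoxyphenyl)ethan-1-one F5. Methylation of the non-chelated, more acidic 4-hydroxyl (MeI, K2CO3, acetone) would give 14.

**Step 5.**
- What may go wrong: conjugate addition of the released N,O-dimethylhydroxylamine to the terminal ynone during work-up, or enolisation of the arylacetamide by the Grignard reagent leading to incomplete conversion.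
- Fallback: it sets out from 9 and returns at 11. Reduction with iBu2AlH (THF, −78 °C) would give 2-(3,4,5-trimethoxyphenyl)acetaldehyde F6. Addition of HC≡CMgBr would give racemic 1-(3,4,5-trimethoxyphenyl)but-3-yn-2-ol F7. Oxidation with Dess–Martin periodinane would give 11 with no amine nucleophile present.

**Step 8.**
- What may go wrong: over-reduction of the chromone C2–C3 double bond on prolonged exposure, or slow hydrogenolysis through catalyst poisoning.
- Fallback: it sets out from 16 and returns at 17. Lewis-acid debenzylation with BCl3 and pentamethylbenzene as cation scavenger (CH2Cl2, −78 °C) spares aryl methyl ethers that are not peri to the carbonyl. It makes no new compound (entry F0).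

**Step 7.**
- What may go wrong: the reaction may stall at the enaminone or at the hydrated ring-closed stage, or the formamide acetal may O-methylate the phenol at high temperature.
- Fallback: it sets out from 14 and returns at 16. Claisen formylation (HCO2Et, NaH, THF, 0 °C to rt) would give 6-(benzyloxy)-2-hydroxy-7-methoxy-3-(3,4,5-trimethoxyphenyl)chroman-4-one F8. Acid-catalysed dehydration (TsOH, toluene, warm) would give 16.

## Further compounds

F1 | step 6 | 2-methoxybenzene-1,4-diol | COc1cc(O)ccc1O
F2 | step 6 | 1-(2,5-dihydroxy-4-methoxyphenyl)-2-(3,4,5-trimethoxyphenyl)ethan-1-one | COc1cc(O)c(cc1O)C(=O)Cc1cc(OC)c(OC)c(OC)c1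
F3 | step 3 | methyl (2Z)-4-(benzyloxy)-3-[(trimethylsilyl)oxy]but-2-enoate | COC(=O)/C=C(/COCc1ccccc1)O[Si](C)(C)C
F4 | step 3 | 4-(benzyloxy)-1-methoxy-1,3-bis[(trimethylsilyl)oxy]buta-1,3-diene (double-bond geometry not defined) | COC(O[Si](C)(C)C)=CC(O[Si](C)(C)C)=COCc1ccccc1
F5 | step 3 | 1-[5-(benzyloxy)-2,4-dihydroxyphenyl]-2-(3,4,5-trimethoxyphenyl)ethan-1-one | Oc1cc(O)c(cc1OCc1ccccc1)C(=O)Cc1cc(OC)c(OC)c(OC)c1
F6 | step 5 | 2-(3,4,5-trimethoxyphenyl)acetaldehyde | COc1cc(CC=O)cc(OC)c1OC
F7 | step 5 | 1-(3,4,5-trimethoxyphenyl)but-3-yn-2-ol (racemic) | C#CC(O)Cc1cc(OC)c(OC)c(OC)c1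
F0 | step 8 | none | none
F8 | step 7 | 6-(benzyloxy)-2-hydroxy-7-methoxy-3-(3,4,5-trimethoxyphenyl)chroman-4-one (mixture of diastereomers, racemic) | COc1cc2OC(O)C(c3cc(OC)c(OC)c(OC)c3)C(=O)c2cc1OCc1ccccc1
A1 | alternative 1 | 3-[2,5-bis(benzyloxy)-4-methoxyphenyl]-4-(3,4,5-trimethoxyphenyl)isoxazole | COc1cc(OCc2ccccc2)c(-c2nocc2-c2cc(OC)c(OC)c(OC)c2)cc1OCc1ccccc1
A2 | alternative 1 | 2,5-bis(benzyloxy)-4-methoxybenzonitrile oxide | COc1cc(OCc2ccccc2)c(C#[N+][O-])cc1OCc1ccccc1
A3 | alternative 1 | 1-[(E)-2-(3,4,5-trimethoxyphenyl)ethenyl]pyrrolidine | COc1cc(/C=C/N2CCCC2)cc(OC)c1OC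
A4 | alternative 2 | 6,7-bis(benzyloxy)-3-(3,4,5-trimethoxyphenyl)-4H-chromen-4-one | O=c1c(-c2cc(OC)c(OC)c(OC)c2)coc2cc(OCc3ccccc3)c(OCc3ccccc3)cc12
A5 | alternative 2 | 4,5-bis(benzyloxy)-2-(trimethylsilyl)phenyl trifluoromethanesulfonate | C[Si](C)(C)c1cc(OCc2ccccc2)c(OCc2ccccc2)cc1OS(=O)(=O)C(F)(F)F
A6 | alternative 2 | methyl 3-oxo-2-(3,4,5-trimethoxyphenyl)propanoate (racemic, enolisable) | COC(=O)C(C=O)c1cc(OC)c(OC)c(OC)c1
A7 | alternative 3 | 6-(benzyloxy)-7-methoxy-3-(3,4,5-trimethoxyphenyl)chroman-4-one (racemic) | COc1cc2OCC(c3cc(OC)c(OC)c(OC)c3)C(=O)c2cc1OCc1ccccc1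
A8 | alternative 3 | 1-[5-(benzyloxy)-2,4-dimethoxyphenyl]-2-diazo-2-(3,4,5-trimethoxyphenyl)ethan-1-one | COc1cc(OC)c(cc1OCc1ccccc1)C(=O)C(=[N+]=[N-])c1cc(OC)c(OC)c(OC)c1
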